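**Retrosynthetic overview**
1. Target 20 comes from flavonol 19 by a final hydrogenolysis of its three benzyl ethers.
2. The strategy rests on ring C (O1–C2–C3–C4–C4a–C8a, with the C2 aryl and the C3 hydroxyl): it is a 2'-hydroxychalcone plus one oxygen atom, so O1–C2 and C3–OH are cut (Algar–Flynn–Oyamada) to give chalcone 17. Ring C is the only ring formed; rings A and B are bought as arenes.
3. Chalcone 17 is cut at its Cα=Cβ bond (Claisen–Schmidt) into ring A acetophenone 6 and ring B aldehyde 16.
4. Acetophenone 6 comes from phloroacetophenone 1 by 4-O-benzylation, mono-O-methylation, Elbs para-hydroxylation (the future C6–O) and a second O-methylation.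
5. Aldehyde 16 comes from 4-bromo-2-iodophenol 11 by benzylation, B-alkyl Suzuki coupling at C–I with the 9-BBN adduct of alkene 10 (three steps from (R)-Roche ester 7), and Br/Li exchange–formylation.

Key step: step 12

Remark: the side-chain stereocentre is bought with (R)-Roche ester and no bond to it is ever broken; its descriptor changes from R (7, 8, 9) to S (10 onwards) only because the CIP priorities of its substituents change.

**Route**

Step 1
Reactants: 1 2',4',6'-trihydroxyacetophenone (dried)
Product: 2 1-[4-(benzyloxy)-2,6-dihydroxyphenyl]ethan-1-one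
Conditions: BnBr (1.0 equiv), K2CO3 (1.1 equiv), DMF, 0 °C to rt
Reagents that add atoms: benzyl bromide, BrCc1ccccc1
Why: Williamson etherification; the 4-OH is the most acidic and the only hydroxyl not hydrogen-bonded to the carbonyl, so one equivalent of weak base and halide should alkylate it first.

Step 2
Reactants: 2 1-[4-(benzyloxy)-2,6-dihydroxyphenyl]ethan-1-one
Product: 3 1-[4-(benzyloxy)-2-hydroxy-6-methoxyphenyl]ethan-1-one
Conditions: Me2SO4 (1.05 equiv), K2CO3, acetone, reflux
Reagents that add atoms: dimethyl sulfate, COS(=O)(=O)OC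
Why: O-methylation of one of two equivalent phenols; the remaining hydroxyl stays chelated to the carbonyl and resists a second methylation.

Step 3
Reactants: 3 1-[4-(benzyloxy)-2-hydroxy-6-methoxyphenyl]ethan-1-one
Product: 5 1-[4-(benzyloxy)-2,5-dihydroxy-6-methoxyphenyl]ethan-1-one, via aryl sulfate potassium salt 4 (not isolated)
Conditions: K2S2O8 (1.2 equiv), 10 % aq KOH, pyridine, 0 °C to rt; acidify to pH 4 and extract unchanged 3; then 2 M HCl, Na2SO3, toluene, 80 °C
Reagents that add atoms: potassium peroxodisulfate, [K+].[K+].[O-]S(=O)(=O)OOS(=O)(=O)[O-]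
Why: Elbs persulfate oxidation; the phenoxide attacks the peroxide oxygen through its para carbon (C5, flanked by two alkoxy groups) to give the aryl sulfate, which dilute acid hydrolyses to the hydroquinone.

Step 4
Reactants: 5 1-[4-(benzyloxy)-2,5-dihydroxy-6-methoxyphenyl]ethan-1-one
Product: 6 1-[4-(benzyloxy)-2-hydroxy-5,6-dimethoxyphenyl]ethan-1-one
Conditions: Me2SO4 (1.05 equiv), K2CO3, acetone, reflux
Reagents that add atoms: dimethyl sulfate, COS(=O)(=O)OC
Why: Selective O-methylation; the new 5-OH is free, whereas the 2-OH is held in a hydrogen bond to the ketone and should remain untouched with one equivalent of reagent.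

Step 5
Reactants: 7 methyl (R)-3-hydroxy-2-methylpropanoate
Product: 8 methyl (R)-3-(benzyloxy)-2-methylpropanoate
Conditions: BnOC(=NH)CCl3 (1.3 equiv), TfOH (cat.), CH2Cl2/cyclohexane, 0 °C to rt
Reagents that add atoms: benzyl 2,2,2-trichloroacetimidate, N=C(OCc1ccccc1)C(Cl)(Cl)Cl
Why: Acid-catalysed benzylation with a trichloroacetimidate avoids base, so the α-stereocentre cannot epimerise and the β-hydroxy ester cannot eliminate.

Step 6
Reactants: 8 methyl (R)-3-(benzyloxy)-2-methylpropanoate
Product: 9 (R)-3-(benzyloxy)-2-methylpropanal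
Conditions: i-Bu2AlH (1.05 equiv), CH2Cl2, −78 °C; MeOH, then aq potassium sodium tartrate (KNaC4H4O6); crude 9 used at once
Reagents that add atoms: none
Why: Partial reduction of an ester with i-Bu2AlH; the tetrahedral aluminium hemiacetal is stable at −78 °C and releases the aldehyde only on work-up, and the cold neutral conditions preserve the α-stereocentre.

Step 7
Reactants: 9 (R)-3-(benzyloxy)-2-methylpropanal
Product: 10 (S)-4-(benzyloxy)-3-methylbut-1-ene
Conditions: Ph3PCH3Br, KN(SiMe3)2, THF, 0 °C; then 9, −78 °C to 0 °C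
Reagents that add atoms: methyltriphenylphosphonium bromide, C[P+](c1ccccc1)(c1ccccc1)c1ccccc1.[Br-]
Why: Wittig methylenation; addition of the unstabilised ylide to the aldehyde at low temperature should be faster than enolisation, so the stereocentre is carried through unchanged.

Step 8
Reactants: 11 4-bromo-2-iodophenol
Product: 12 1-(benzyloxy)-4-bromo-2-iodobenzene
Conditions: BnBr, K2CO3, DMF, rt
Reagents that add atoms: benzyl bromide, BrCc1ccccc1
Why: Williamson etherification of a single acidic phenol.

Step 9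
Reactants: 10 (S)-4-(benzyloxy)-3-methylbut-1-ene, 12 1-(benzyloxy)-4-bromo-2-iodobenzene
Product: 14 1-(benzyloxy)-2-[(3S)-4-(benzyloxy)-3-methylbutyl]-4-bromobenzene, via B-alkyl-9-BBN borane 13 (not isolated)
Conditions: 10, 9-BBN dimer, THF, 0 °C to rt; then 12 (1.1 equiv), PdCl2(dppf)·CH2Cl2 (5 mol %), 3 M aq K3PO4, DMF, rt
Reagents that add atoms: none
Why: Anti-Markovnikov hydroboration followed by B-alkyl Suzuki–Miyaura coupling; oxidative addition into C–I is much faster than into C–Br at room temperature, and the stereocentre lies two carbons from boron and is not involved.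

Step 10
Reactants: 14 1-(benzyloxy)-2-[(3S)-4-(benzyloxy)-3-methylbutyl]-4-bromobenzene
Product: 16 4-(benzyloxy)-3-[(3S)-4-(benzyloxy)-3-methylbutyl]benzaldehyde, via aryllithium 15 (not isolated)
Conditions: n-BuLi (1.1 equiv), THF, −78 °C; DMF, −78 °C to 0 °C; aq NH4Cl
Reagents that add atoms: N,N-dimethylformamide, CN(C)C=O
Why: Bromine–lithium exchange and formylation of the aryllithium with DMF; at −78 °C the exchange should outrun deprotonation of the benzyl ethers.

Step 11
Reactants: 6 1-[4-(benzyloxy)-2-hydroxy-5,6-dimethoxyphenyl]ethan-1-one, 16 4-(benzyloxy)-3-[(3S)-4-(benzyloxy)-3-methylbutyl]benzaldehyde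
Product: 17 (2E)-1-[4-(benzyloxy)-2-hydroxy-5,6-dimethoxyphenyl]-3-{4-(benzyloxy)-3-[(3S)-4-(benzyloxy)-3-methylbutyl]phenyl}prop-2-en-1-one
Conditions: KOH (50 % aq), EtOH/THF, 0 °C to rt; then 1 M HCl
Reagents that add atoms: none
Why: Claisen–Schmidt condensation; the methyl ketone enolate adds to the non-enolisable aldehyde and E1cB dehydration gives the conjugated (E)-enone, which stays open as its phenoxide in strong base.

Step 12
Reactants: 17 the 2'-hydroxychalcone from step 11
Product: 19 7-(benzyloxy)-2-{4-(benzyloxy)-3-[(3S)-4-(benzyloxy)-3-methylbutyl]phenyl}-3-hydroxy-5,6-dimethoxy-4H-chromen-4-one, via trans-dihydroflavonol 18 (not isolated)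
Conditions: 30 % aq H2O2, 2 M aq NaOH, MeOH/THF, 0 °C then rt; then 1 M HCl
Reagents that add atoms: hydrogen peroxide, OO
Why: Hydroperoxide anion epoxidises the enone of the chalcone phenoxide (Weitz–Scheffer) and the 2'-phenoxide opens the epoxide at the benzylic β-carbon, or the phenoxide adds first in an oxa-Michael sense and the enolate is then hydroxylated; both paths make O1–C2 and C3–OH and give trans-dihydroflavonol 18, which excess alkaline peroxide dehydrogenates to 19. The closest known reaction type is the alkaline H2O2 conversion of 2'-hydroxychalcones into flavonols, which also covers 6'-methoxy chalcones carrying a para-alkoxy ring B. Ring C closes in a 6-endo mode (6-endo-tet on the epoxide, or 6-endo-trig on the enone). The two sp3 centres of 18 (C2 and C3, trans through anti opening or equilibration) disappear on oxidation, so 19 gains no stereocentre and the remote (S) centre of the side chain takes no part. The selectivity required is attack at Cβ (flavonol) in preference to Cα (5-exo closure to the aurone), which a 6'-methoxy group tends to encourage; the para-benzyloxy group of ring B stabilises positive character at the benzylic carbon and the reaction is started at 0 °C to favour β-opening. With only one unprotected phenol in 17, the ring oxygen must come from the 2'-OH, which locks the 5,6-dimethoxy-7-benzyloxy arrangement of ring A.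

Step 13
Reactants: 19 the tri-O-benzyl flavonol from step 12
Product: 20 3,7-dihydroxy-2-{4-hydroxy-3-[(3S)-4-hydroxy-3-methylbutyl]phenyl}-5,6-dimethoxy-4H-chromen-4-one
Conditions: H2 (1 atm), 10 % Pd/C, EtOAc/MeOH, rt
Reagents that add atoms: none
Why: Hydrogenolysis of two aryl benzyl ethers and one primary alkyl benzyl ether over Pd/C; the tetrasubstituted C2=C3 bond of the pyranone, the methyl ethers and the stereocentre should not be affected.

**Compound list**
1 | 2',4',6'-trihydroxyacetophenone | CC(=O)c1c(O)cc(O)cc1O | starting material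
2 | 1-[4-(benzyloxy)-2,6-dihydroxyphenyl]ethan-1-one | CC(=O)c1c(O)cc(OCc2ccccc2)cc1O | intermediate
3 | 1-[4-(benzyloxy)-2-hydroxy-6-methoxyphenyl]ethan-1-one | CC(=O)c1c(O)cc(OCc2ccccc2)cc1OC | intermediate
4 | potassium 3-acetyl-6-(benzyloxy)-4-hydroxy-2-methoxyphenyl sulfate (not isolated) | CC(=O)c1c(O)cc(OCc2ccccc2)c(OS(=O)(=O)[O-])c1OC.[K+] | intermediate
5 | 1-[4-(benzyloxy)-2,5-dihydroxy-6-methoxyphenyl]ethan-1-one | CC(=O)c1c(O)cc(OCc2ccccc2)c(O)c1OC | intermediate
6 | 1-[4-(benzyloxy)-2-hydroxy-5,6-dimethoxyphenyl]ethan-1-one | CC(=O)c1c(O)cc(OCc2ccccc2)c(OC)c1OC | intermediate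
7 | methyl (R)-3-hydroxy-2-methylpropanoate | COC(=O)[C@H](C)CO | starting material
8 | methyl (R)-3-(benzyloxy)-2-methylpropanoate | COC(=O)[C@H](C)COCc1ccccc1 | intermediate
9 | (R)-3-(benzyloxy)-2-methylpropanal | O=C[C@H](C)COCc1ccccc1 | intermediate
10 | (S)-4-(benzyloxy)-3-methylbut-1-ene | C=C[C@H](C)COCc1ccccc1 | intermediate
11 | 4-bromo-2-iodophenol | Oc1ccc(Br)cc1I | starting material
12 | 1-(benzyloxy)-4-bromo-2-iodobenzene | Brc1ccc(OCc2ccccc2)c(I)c1 | intermediate
13 | 9-[(3S)-4-(benzyloxy)-3-methylbutyl]-9-borabicyclo[3.3.1]nonane (not isolated) | B1(CC[C@H](C)COCc2ccccc2)C2CCCC1CCC2 | intermediate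
14 | 1-(benzyloxy)-2-[(3S)-4-(benzyloxy)-3-methylbutyl]-4-bromobenzene | Brc1ccc(OCc2ccccc2)c(CC[C@H](C)COCc2ccccc2)c1 | intermediate
15 | {4-(benzyloxy)-3-[(3S)-4-(benzyloxy)-3-methylbutyl]phenyl}lithium (not isolated) | [Li]c1ccc(OCc2ccccc2)c(CC[C@H](C)COCc2ccccc2)c1 | intermediate
16 | 4-(benzyloxy)-3-[(3S)-4-(benzyloxy)-3-methylbutyl]benzaldehyde | O=Cc1ccc(OCc2ccccc2)c(CC[C@H](C)COCc2ccccc2)c1 | intermediate
17 | (2E)-1-[4-(benzyloxy)-2-hydroxy-5,6-dimethoxyphenyl]-3-{4-(benzyloxy)-3-[(3S)-4-(benzyloxy)-3-methylbutyl]phenyl}prop-2-en-1-one | COc1c(OCc2ccccc2)cc(O)c(C(=O)/C=C/c2ccc(OCc3ccccc3)c(CC[C@H](C)COCc3ccccc3)c2)c1OC | intermediate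
18 | 7-(benzyloxy)-2-{4-(benzyloxy)-3-[(3S)-4-(benzyloxy)-3-methylbutyl]phenyl}-3-hydroxy-5,6-dimethoxy-2,3-dihydro-4H-chromen-4-one (2,3-trans, both ring configurations; not isolated) | COc1c(OCc2ccccc2)cc2OC(c3ccc(OCc4ccccc4)c(CC[C@H](C)COCc4ccccc4)c3)C(O)C(=O)c2c1OC | intermediate
19 | 7-(benzyloxy)-2-{4-(benzyloxy)-3-[(3S)-4-(benzyloxy)-3-methylbutyl]phenyl}-3-hydroxy-5,6-dimethoxy-4H-chromen-4-one | COc1c(OCc2ccccc2)cc2oc(-c3ccc(OCc4ccccc4)c(CC[C@H](C)COCc4ccccc4)c3)c(O)c(=O)c2c1OC | intermediate
20 | 3,7-dihydroxy-2-{4-hydroxy-3-[(3S)-4-hydroxy-3-methylbutyl]phenyl}-5,6-dimethoxy-4H-chromen-4-one | COc1c(O)cc2oc(-c3ccc(O)c(CC[C@H](C)CO)c3)c(O)c(=O)c2c1OC | target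

**Step count**
Total: 13 steps. Longest linear sequence: 8 steps (7 to 20 through steps 5, 6, 7, 9, 10, 11, 12 and 13).

**Steps most likely to fail**

Step 12. The phenoxide may close on the α-carbon of the epoxide (5-exo) and give the aurone, which the 6'-methoxy group promotes, or alkaline peroxide may degrade the chalcone before closure. The fallback sets out from 17 and comes back at 19, separating ring closure from C3 hydroxylation so that no aurone branch exists. Heating 17 with I2 (10 mol %) in DMSO at 120 °C should effect oxa-Michael closure and dehydrogenation to the flavone 7-(benzyloxy)-2-{4-(benzyloxy)-3-[(3S)-4-(benzyloxy)-3-methylbutyl]phenyl}-5,6-dimethoxy-4H-chromen-4-one F1. Dimethyldioxirane in acetone/CH2Cl2 at 0 °C should then epoxidise the C2=C3 bond to the flavone 2,3-epoxide F2. Catalytic TsOH in CH2Cl2 should open the epoxide and tautomerise it to flavonol 19.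

Step 3. Sulfation of the chelated, acyl-deactivated phenoxide may stop at low conversion, and material may be lost through oxidative tar formation or partial benzyl ether cleavage during the hot acid hydrolysis. The fallback sets out from 3 and comes back at 5 by a radical oxidation instead of the persulfate route. Potassium nitrosodisulfonate, (KSO3)2NO (2.2 equiv), in KH2PO4-buffered aqueous acetone at rt (Teuber oxidation) should give the para-quinone 2-acetyl-5-(benzyloxy)-3-methoxycyclohexa-2,5-diene-1,4-dione F3. Shaking its EtOAc solution with aqueous Na2S2O4 should reduce it to hydroquinone 5.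

Step 7. The basic ylide may enolise aldehyde 9 and erode the enantiopurity of the α-stereocentre, which cannot be corrected later. The fallback sets out from 9 and comes back at 10 by a Peterson olefination, which uses a weakly basic nucleophile. Me3SiCH2MgCl in Et2O at −78 °C should add to 9 to give the β-hydroxysilane (3R)-4-(benzyloxy)-3-methyl-1-(trimethylsilyl)butan-2-ol F4 (both carbinol epimers, which converge). KH in THF at 0 °C should then bring about syn-elimination to alkene 10.

**Further compounds**
F1 | step 12 | 7-(benzyloxy)-2-{4-(benzyloxy)-3-[(3S)-4-(benzyloxy)-3-methylbutyl]phenyl}-5,6-dimethoxy-4H-chromen-4-one | COc1c(OCc2ccccc2)cc2oc(-c3ccc(OCc4ccccc4)c(CC[C@H](C)COCc4ccccc4)c3)cc(=O)c2c1OC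
F2 | step 12 | 4-(benzyloxy)-1a-{4-(benzyloxy)-3-[(3S)-4-(benzyloxy)-3-methylbutyl]phenyl}-5,6-dimethoxy-1a,7a-dihydro-7H-oxireno[2,3-b]chromen-7-one (the 2,3-epoxide of F1, both epoxide faces) | COc1c(OCc2ccccc2)cc2OC3(c4ccc(OCc5ccccc5)c(CC[C@H](C)COCc5ccccc5)c4)OC3C(=O)c2c1OC
F3 | step 3 | 2-acetyl-5-(benzyloxy)-3-methoxycyclohexa-2,5-diene-1,4-dione | CC(=O)C1=C(OC)C(=O)C(OCc2ccccc2)=CC1=O
F4 | step 7 | (3R)-4-(benzyloxy)-3-methyl-1-(trimethylsilyl)butan-2-ol (both C2 epimers) | C[Si](C)(C)CC(O)[C@H](C)COCc1ccccc1
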